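If partner left the flask as product and by no other exit, its charge of 1.72 M covers the 1.56 M of the two substrates on paper, with 0.160 M over. The runs stall short of that, so partner needs a ledger with two exits.

| setting | elm | cedar | flask |
|---|---|---|---|
| left-handed substrate | 0.78 M | 0.78 M | 0.78 M |
| right-handed substrate | 0.78 M | 0.78 M | 0.78 M |
| partner | 1.72 M | 1.72 M | 1.72 M |
| catalyst | 8.6 mM | 13 mM | 8.6 mM |
| remark | the very flask that is asked about, followed so far | run made earlier |  |
| time |  |  | 2.0 h |

| run | time / min | left-handed substrate / % | right-handed substrate / % | left-handed product / % |
|---|---|---|---|---|
| elm | 6.00 | 35.7 | 48.2 | 13.3 |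
| elm | 15.0 | 27.0 | 45.5 | 20.9 |
| elm | 30.0 | 22.9 | 40.5 | 25.5 |
| elm | 50.0 | 22.9 | 33.5 | 26.1 |
| cedar | 30.0 | 18.9 | 37.1 | 29.6 |
| cedar | 60.0 | 16.7 | 28.5 | 29.3 |
| cedar | 90.0 | 20.4 | 25.3 | 28.1 |
| cedar | 120 | 20.7 | 23.3 | 27.4 |

(scatter of a reading: 1 percentage point)

1. part of the left-handed substrate and right-handed substrate charged together that has reacted at 2.0 h
2. excess of left-handed product over right-handed product in the product at 2.0 h
3. excess of right-handed substrate over left-handed substrate among what is left of the two at 2.0 h

- catalyst is single-handed; left-handed substrate and right-handed substrate are mirror images of each other, charged as a racemate, each of them at the stated concentration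
- on the list of suspects stand: partner + catalyst + left-handed substrate -> catalyst + left-handed product; partner + catalyst + right-handed substrate -> catalyst + right-handed product; left-handed substrate <-> right-handed substrate; partner -> decomposed reagent; left-handed product <-> right-handed product
- an excess is the difference of the two amounts in percent of their sum
- an excess is below zero if the other one leads

At any moment the product exit runs in proportion to c(partner), c(catalyst) and c(substrate), the decomposition exit in proportion to c(partner). In their comparison c(partner) cancels, which leaves c(catalyst) times c(substrate), and that comparison drifts against product as substrate falls.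

Cedar nearly closes its books: conversion reads 54.3% at 90.0 min and 56.0% at 120 min. Product takes 0.874 M of partner, and the ledger enters the remaining 0.846 M as decomposed. Lumping both substrates as one pool gives the exchange number 74.6 M⁻²: the natural logarithm of substrate charged over substrate left, per molar of partner decomposed and per molar of catalyst.

Elm, the very flask asked about, has the same charge with less catalyst. Its reading of 43.6% at 50.0 min leaves 1.04 M for the decomposition entry, and the exchange number turns that into 48.7%. Re-entering this gives 46.0%, so this ledger balances between them, near 47.3%.

The forecast stands somewhat higher, at 50%, with 2% and 7% for the excesses; for conversion it reasons that “the remaining partner adds about 6”.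

The flask gives 49.2%, 1.94% and 4.86%.

    partner + catalyst + left-handed substrate → catalyst + left-handed product (k = 4.20 M⁻² min⁻¹)
    partner + catalyst + right-handed substrate → catalyst + right-handed product (k = 0.170 M⁻² min⁻¹)
    left-handed substrate ⇌ right-handed substrate (k = 0.0171 min⁻¹)
    partner → decomposed reagent (k = 0.0212 min⁻¹)
    left-handed product ⇌ right-handed product (k = 0.0261 min⁻¹)

Decomposition is a part of why the flask stands at 49.2%: with the loss of partner to decomposed reagent taken away, the run reaches 75.5%. The product excess of 1.94% comes mainly from the exchange of left-handed product with right-handed product: without it the run keeps 88.9%. At 2.00 h the flask holds 1.34% of its partner and 0.929 M of decomposed reagent, which puts its exchange number at 84.9 M⁻², against 74.6 M⁻² from cedar. Entered with the 0.783 M decomposed in the neighbour flask charged with 0.015 M of catalyst, cedar's number gives 58.4% reacted; that flask gives 59.2%.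

(The readings come from a simulation with made-up constants; the scatter is artificial.)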